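A one-to-one reaction that runs one way only cannot stand still at 64.5% of product with 0.90 M of nucleophile charged against 0.80 M of electrophile, yet the summer run gives that reading at 2.00 h and again at 2.50 h.

| flask | electrophile | nucleophile | gas | remark | time |
|---|---|---|---|---|---|
| summer | 0.80 M | 0.90 M | 100 mM (held) | run made earlier |  |
| midnight | 0.80 M | 1.3 M | 100 mM (held) | run made earlier |  |
| flask | 0.80 M |  | 100 mM (held) |  | 2.0 h |

| run | time / h | product / % |
|---|---|---|
| summer | 0.667 | 48.8 |
| summer | 1.33 | 59.8 |
| summer | 2.00 | 64.5 |
| summer | 2.50 | 64.5 |
| midnight | 0.667 | 63.3 |
| midnight | 1.33 | 75.4 |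
| midnight | 2.00 | 82.9 |
| midnight | 2.50 | 85.3 |

(standard deviation of a reading: 1 percentage point)

* the concentration of nucleophile at which the part of the electrophile that has reacted at 2.0 h is just 95%, in M

For whoever takes over the bench: we read that stall as nucleophile being the limiting reagent, and define the price p, nucleophile charged per electrophile reacted at the stall, as 1.74. Leave the gas held at 100 mM, as it was when p was read.

At that price, reacting all the electrophile costs a = 1.40 M. We take free nucleophile as the charge minus p times the electrophile reacted, with a rate proportional to free nucleophile times electrophile. Integrating this over the midnight run up to its reading at 2.00 h gives a rate constant times time of 4.61 L mol⁻¹. A steady surplus above a would have to be 0.650 M; one correction through the integrated law brings it to 0.423 M, and a Newton step on that law from there gives our charge, 1.74 M.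

The forecast gave 2 M (1.65 M to 2.6 M), “with the mechanism uncertain”. The flask gives 1.80 M.

    gas ⇌ free base, rate k1*(csat - [free base]) (kL = 0.0133 min⁻¹)
    acid set free + free base ⇌ salt of the base, settled at all times (K = 2.11 × 10⁵ L mol⁻¹)
    electrophile + nucleophile → acid set free + product (k = 0.0384 L mol⁻¹ min⁻¹)
    nucleophile + acid set free ⇌ protonated nucleophile, settled at all times (K = 79.0 L mol⁻¹)
    free base + product ⇌ idle adduct, settled at all times (K = 285 L mol⁻¹)

In this flask, half the turnover of electrophile with nucleophile up to 2.0 h is done by 0.207 h, sooner than the 1.00 h for the passage of gas into free base. At price p, this charge stands 0.472 M above the cost of 95%, and at 2.00 h the free nucleophile is 24.8% of the charge, 0.446 M.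

The readings stem from a simulated flask from invented constants; the scatter is artificial.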